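I wrote a balance first.

- elm: electrophile 34 mM; nucleophile 82 mM; free base 68 mM; run made earlier
- flask: electrophile 34 mM; nucleophile 40.8 mM; free base 68.0 mM; time 6.0 min

elm run (percent of the electrophile charged)

| time / s | electrophile / % | target / % |
|---|---|---|
| 10.0 | 78.9 | 19.6 |
| 15.0 | 69.8 | 30.6 |
| 30.0 | 53.3 | 45.2 |
| 50.0 | 37.7 | 57.5 |
| 60.0 | 34.1 | 62.2 |
| 80.0 | 24.1 | 70.6 |
| 120 | 14.1 | 77.3 |

(scatter of a reading: 1 percentage point)

- percent here means electrophile units held: one side product counts as two
- the numbers in the tables scatter with a standard deviation of 1 percentage point
- the reaction counts as stopped when no species that holds the electrophile changes by six tenths of a point or more over the second half of the time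

* why nothing more happens at 6.0 min, or that something still does (forward and back rates have come level / all of the electrophile has reacted / it is still moving / the free base has run out first / the nucleophile has run out first)
* conversion of electrophile at 6.0 min
* amount of target at 6.0 min, in percent of the electrophile charged
* amount of side product at 6.0 min, in percent of the electrophile charged

I took the electrophile, the smaller charge in this flask, as the reagent to balance. I assumed each main step took one electrophile and one nucleophile to give one target, and each side step took one target and one more electrophile:

c_electrophile = 34 mM − 2·(40.8 mM − c_nucleophile) + c_target

First I reckoned the main step alone. By 120 s the elm run had lost 8.60% to side product, which meant 1.46 mM of side steps and 27.7 mM of main steps. Its electrophile gave a rate constant of 0.268 M⁻¹ s⁻¹. With that constant alone, my flask reached 84.8% target at 6.0 min.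

Then I added the side step. Both steps need electrophile, so it cancels from their ratio:

side rate / main rate = S·c_target / c_nucleophile

I called S the selectivity factor, the side step's rate constant over the main step's, and summed this ratio over the elm run to get 0.239, a reading that carries the scatter. Integrated, the ratio gives:

c_target = [c_nucleophile,start·(c_nucleophile/c_nucleophile,start)^S − c_nucleophile] / (1 − S)

Stepping both rates by hand left a third of the nucleophile, 13.6 mM. So target fell to 23.4 mM, or 68.8%, and the balance left 8.72% electrophile.

The free base came last. At 68.0 mM it was charged at twice the electrophile, so I judged that it would not limit and added nothing for it.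

The forecast said it is still moving, with conversion 90%, target 69.5% and side product 20.5%, on the grounds that “This late loss suggests the side product forms from target plus electrophile”.

    electrophile + nucleophile → acid set free + target (k = 0.321 M⁻¹ s⁻¹)
    nucleophile + acid set free ⇌ protonated nucleophile, settled at all times (K = 820 M⁻¹)
    acid set free + free base ⇌ salt of the base (K = 6100 M⁻¹, k = 1.10 M⁻¹ s⁻¹)
    acid set free → by-product carried off (k = 0.0120 s⁻¹)
    electrophile + target → side product (k = 0.0611 M⁻¹ s⁻¹)

The flask gave it is still moving: conversion 86.4%, target 62.9%, 6.6 percentage points under the forecast, and side product 23.5%. At 6.00 min it held 26% of its nucleophile free, beside 4.71 mM of protonated nucleophile. Through S, those amounts put target made against target used at 2.10; the flask's own rates gave 2.63. In the neighbour flask with 20 mM of electrophile, the same reckoning gave 4.80, and that flask ended with 80.3% target and 12.9% side product.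

All runs stem from a simulated flask for an exercise; noise was put on by code.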